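**Plan**

1. Retrosynthetic cuts, in order: aryl C–CHO (last-step ortho-formylation of a resorcinol whose two open positions are equivalent); C9–CH3 (1,6-cuprate addition to a ring-A dienone); C1=C2 and C1–C10 (aldol closure of ring A onto a formyl group carried by C10); C9–C11 (condensation of a ring-B ketone with an aryl aldehyde); C4–C3 (vinyl cuprate addition to pulegone).
2. Forward: ring B is (R)-pulegone, and vinyl addition builds the quaternary C4. C9 is the only α-methylene of the ring-B C10 ketone and is condensed with C11, the formyl carbon of the aryl aldehyde. C11 sits between two ortho oxygens, so it is installed by ortho-lithiation.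
3. The benzylidene is reduced in the 1,4 sense to the C9=C10 enol triflate. Wacker oxidation (C3=O), carbonylation (C1) and aldol condensation then close ring A as the dienone O=C3–C2=C1–C10=C9.
4. Stereochemistry: C8 comes from pulegone; C5 is set by equilibration α to the C10 ketone; C9 by axial 1,6-delivery of methyl to a locked half-chair, so that CH2Ar, attached while C9 was trigonal, ends equatorial; C3 by equatorial hydride delivery.
5. Endgame: non-protic removal of the acetals, then ortho-formylation.

Key step: step 4

Remark: locants C1–C11 are the drimane-type positions of the target (C3 carbinol, C4 CMe2, C5 ring-fusion CH, C8 CH–CH3, C9 quaternary carbon, C10 sp2 ring-fusion carbon, C11 benzylic CH2); Ar = 2,6-bis(methoxymethoxy)-4-[(methoxymethoxy)methyl]phenyl; the target is taken as the open hydroxy-aldehyde, as drawn.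

**Step 1**
Reactants: 1 3,5-dihydroxybenzyl alcohol
Product: 2 tris(methoxymethyl) ether
Conditions: NaH, MOMCl, THF/DMF, 0 °C → rt
Reagents that add atoms: chloromethyl methyl ether, COCCl
Why: Williamson-type O-alkylation of the two phenoxides and the benzylic alkoxide gives acetals that direct the metalation of step 2 and should survive base, hydride, organocopper and palladium chemistry; no stereocenter.

**Step 2**
Reactants: 2 tris(methoxymethyl) ether
Product: 4 aryl aldehyde Ar–CHO, via aryllithium 3 (not isolated)
Conditions: n-BuLi, TMEDA, THF, 0 °C; DMF, 0 °C → rt; H2O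
Reagents that add atoms: N,N-dimethylformamide, CN(C)C=O
Why: Directed ortho-metalation should occur at the ring C–H flanked by the two OMOM groups (two cooperating directing groups), and the aryllithium is formylated by DMF; no stereocenter.

**Step 3**
Reactants: 5 (R)-pulegone
Product: 7 trans-ketone, via bromomagnesium enolate 6 (not isolated)
Conditions: CH2=CHMgBr, CuBr·SMe2 (10 mol %), THF, −30 → 0 °C; H2O; then KOH, EtOH, reflux
Reagents that add atoms: vinylmagnesium bromide, C=C[Mg]Br
Why: Copper-catalysed 1,4-addition of the Grignard reagent to the s-cis β,β-disubstituted enone builds the quaternary C4 (a reaction type established for pulegone), and base equilibration of C5 (α to the C10 ketone) should leave mainly the diequatorial trans isomer, so C5 is set under thermodynamic control by the C8 methyl stereocenter.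

**Step 4**
Reactants: 7 trans-ketone; 4 aryl aldehyde Ar–CHO
Product: 11 (E)-benzylidene ketone, via lithium enolate 8 (not isolated), via lithium aldolate 9 (not isolated), via aldol mesylate 10 (not isolated)
Conditions: LiN(i-Pr)2, THF, −78 °C; 4, −78 °C; MsCl, −78 → 0 °C; Et3N, 0 °C → rt
Reagents that add atoms: none
Why: Kinetic deprotonation removes a proton from C9, the only α-methylene of the C10 ketone (the other α-carbon, C5, is a methine shielded by the quaternary C4); the lithium enolate adds to the formyl carbon of 4 through a closed six-membered transition state, and mesylation of the aldolate followed by amine-induced E1cB loss of methanesulfonate gives the conjugated benzylidene ketone. The closest known reaction type is the directed crossed aldol (Claisen–Schmidt) condensation of a 2-alkylcyclohexanone with a 2,6-dialkoxybenzaldehyde. No ring is closed; the two transient stereocenters (C9 and C11) vanish on elimination, and the E geometry expected from the E1cB step is inconsequential because C11 becomes CH2 in step 5. The selectivity needed is enolisation at C9 rather than C5 without epimerisation of C5, and it is secured by the CH2-versus-hindered-CH difference, the low temperature and the weak amine base. The bond is made at this stage on purpose: in the target CH2Ar is equatorial and CH3 axial on C9, so the large group is attached while C9 can be kept trigonal (benzylidene, then enol triflate, then dienone) and the small methyl group is the one delivered last and axially (step 9).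

**Step 5**
Reactants: 11 (E)-benzylidene ketone
Product: 13 enol triflate, via lithium enolate 12 (not isolated)
Conditions: LiBH(s-Bu)3, THF, −78 °C; PhNTf2, −78 → 0 °C
Reagents that add atoms: N-phenylbis(trifluoromethanesulfonimide), O=S(=O)(N(c1ccccc1)S(=O)(=O)C(F)(F)F)C(F)(F)F
Why: Conjugate (1,4) hydride addition of the hindered borohydride to the exocyclic enone should give the C9=C10 enolate regiospecifically, and O-sulfonylation traps it (reductive enol triflate formation); no new stereocenter, C5 and C8 are untouched.

**Step 6**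
Reactants: 13 enol triflate
Product: 14 methyl ketone triflate
Conditions: PdCl2 (10 mol %), CuCl, O2 (1 atm), DMF/H2O, rt
Reagents that add atoms: water, O
Why: Tsuji–Wacker oxidation, by Markovnikov hydroxypalladation of the monosubstituted vinyl group, should give the methyl ketone (C3 with its C2 methyl) while the tetrasubstituted enol triflate and the acetals stay inert; no stereocenter.

**Step 7**
Reactants: 14 methyl ketone triflate
Product: 15 keto-enal
Conditions: Pd(PPh3)4 (5 mol %), CO (1 atm), Bu3SnH (slow addition), LiCl, THF, 50 °C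
Reagents that add atoms: carbon monoxide, [C-]#[O+]
Why: Stille-type reductive carbonylation of the enol triflate (oxidative addition to zerovalent palladium, CO insertion, hydride transfer from tin, reductive elimination) installs C1 as a formyl group on C10; no stereocenter.

**Step 8**
Reactants: 15 keto-enal
Product: 16 ring-A dienone
Conditions: (PhCH2)2NH2+ CF3CO2− (0.3 equiv), benzene, 50 °C
Reagents that add atoms: none
Why: Intramolecular aldol condensation (6-(enolexo)-exo-trig attack of the methyl ketone carbon C2 on the aldehyde C1, then dehydration) closes ring A as the linear dienone, and the mild ammonium salt should leave the acidic C8–H and C11–H2 untouched; no new stereocenter.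

**Step 9**
Reactants: 16 ring-A dienone
Product: 18 β,γ-enone, via lithium dienolate 17 (not isolated)
Conditions: Me2CuLi (from MeLi, CuBr·SMe2), Et2O/THF, −40 → 0 °C; AcOH, −78 °C
Reagents that add atoms: lithium dimethylcuprate, [Li+].C[Cu-]C
Why: 1,6-Conjugate addition of the cuprate to the linear dienone (as in the 7α-methylation of steroidal 4,6-dien-3-ones) should deliver methyl to C9 axially from the α face, anti to the pseudoaxial H8 of a ring-B half-chair fixed by the planar ring A, which leaves CH2Ar equatorial; kinetic protonation of the dienolate at C2 gives the C1=C10 β,γ-enone.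

**Step 10**
Reactants: 18 β,γ-enone
Product: 19 3α-alcohol
Conditions: LiBH(s-Bu)3, THF, −78 °C; H2O
Reagents that add atoms: none
Why: Reduction of the 4,4-dimethyl-3-ketone by a bulky trialkylborohydride should proceed by equatorial hydride delivery to give the axial (3R) alcohol, as with 4,4-dimethyl-3-oxo terpenoids, and the cold non-basic conditions should keep the alkene out of conjugation.

**Step 11**
Reactants: 19 3α-alcohol
Product: 20 resorcinol triol
Conditions: Me3SiOTf, 2,2′-bipyridyl, CH2Cl2, 0 °C → rt; H2O
Reagents that add atoms: none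
Why: Silyl triflate/bipyridyl activation of the three methoxymethyl acetals followed by hydrolysis (acetal cleavage) removes them under buffered, non-protic conditions, avoiding the Brønsted acid that could add a freed phenol across the C1=C10 alkene; no stereocenter changes.

**Step 12**
Reactants: 20 resorcinol triol
Product: 21 target
Conditions: MgCl2, Et3N, (CH2O)n, MeCN, 70 °C
Reagents that add atoms: formaldehyde (as paraformaldehyde), C=O
Why: Casnati–Skattebøl ortho-formylation: the magnesium phenoxide directs hydroxymethylation ortho to OH and a second formaldehyde accepts hydride to give the salicylaldehyde; the two open ring positions are constitutionally equivalent and the first formyl group deactivates the ring, so a single mono-aldehyde is expected under conditions harmless to the alkene.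

**Compound list**

1 | 3,5-dihydroxybenzyl alcohol | OCc1cc(O)cc(O)c1 | starting material
2 | 1,3-bis(methoxymethoxy)-5-[(methoxymethoxy)methyl]benzene | COCOCc1cc(OCOC)cc(OCOC)c1 | intermediate
3 | [2,6-bis(methoxymethoxy)-4-[(methoxymethoxy)methyl]phenyl]lithium (Ar–Li) | [Li]c1c(OCOC)cc(COCOC)cc1OCOC | intermediate
4 | 2,6-bis(methoxymethoxy)-4-[(methoxymethoxy)methyl]benzaldehyde (Ar–CHO) | O=Cc1c(OCOC)cc(COCOC)cc1OCOC | intermediate
5 | (R)-(+)-pulegone, (5R)-5-methyl-2-(propan-2-ylidene)cyclohexan-1-one | C[C@@H]1CCC(=C(C)C)C(=O)C1 | starting material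
6 | bromomagnesium (5R)-5-methyl-2-(2-methylbut-3-en-2-yl)cyclohex-1-en-1-olate | C[C@@H]1CCC(C(C)(C)C=C)=C(O[Mg]Br)C1 | intermediate
7 | (2S,5R)-5-methyl-2-(2-methylbut-3-en-2-yl)cyclohexan-1-one (trans) | C[C@@H]1CC[C@@H](C(C)(C)C=C)C(=O)C1 | intermediate
8 | lithium (3R,6S)-3-methyl-6-(2-methylbut-3-en-2-yl)cyclohex-1-en-1-olate | C[C@@H]1CC[C@@H](C(C)(C)C=C)C(O[Li])=C1 | intermediate
9 | lithium aldolate, (3R,6S)-2-[Ar(lithiooxy)methyl]-3-methyl-6-(2-methylbut-3-en-2-yl)cyclohexan-1-one, epimers at ring C2 and at the carbinol carbon | C[C@@H]1CC[C@@H](C(C)(C)C=C)C(=O)C1C(O[Li])c2c(OCOC)cc(COCOC)cc2OCOC | intermediate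
10 | aldol mesylate, (3R,6S)-2-[Ar(methanesulfonyloxy)methyl]-3-methyl-6-(2-methylbut-3-en-2-yl)cyclohexan-1-one, same epimer mixture | C[C@@H]1CC[C@@H](C(C)(C)C=C)C(=O)C1C(OS(C)(=O)=O)c2c(OCOC)cc(COCOC)cc2OCOC | intermediate
11 | (2E,3R,6S)-2-(Ar-methylidene)-3-methyl-6-(2-methylbut-3-en-2-yl)cyclohexan-1-one | C[C@@H]1CC[C@@H](C(C)(C)C=C)C(=O)/C1=C/c2c(OCOC)cc(COCOC)cc2OCOC | intermediate
12 | lithium (3R,6S)-2-(ArCH2)-3-methyl-6-(2-methylbut-3-en-2-yl)cyclohex-1-en-1-olate | C[C@@H]1CC[C@@H](C(C)(C)C=C)C(O[Li])=C1Cc2c(OCOC)cc(COCOC)cc2OCOC | intermediate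
13 | (3R,6S)-2-(ArCH2)-3-methyl-6-(2-methylbut-3-en-2-yl)cyclohex-1-en-1-yl trifluoromethanesulfonate | C[C@@H]1CC[C@@H](C(C)(C)C=C)C(OS(=O)(=O)C(F)(F)F)=C1Cc2c(OCOC)cc(COCOC)cc2OCOC | intermediate
14 | (3R,6S)-2-(ArCH2)-3-methyl-6-(2-methyl-3-oxobutan-2-yl)cyclohex-1-en-1-yl trifluoromethanesulfonate | C[C@@H]1CC[C@@H](C(C)(C)C(C)=O)C(OS(=O)(=O)C(F)(F)F)=C1Cc2c(OCOC)cc(COCOC)cc2OCOC | intermediate
15 | (3R,6R)-2-(ArCH2)-3-methyl-6-(2-methyl-3-oxobutan-2-yl)cyclohex-1-ene-1-carbaldehyde | C[C@@H]1CC[C@@H](C(C)(C)C(C)=O)C(C=O)=C1Cc2c(OCOC)cc(COCOC)cc2OCOC | intermediate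
16 | (6R,8aR)-5-(ArCH2)-1,1,6-trimethyl-6,7,8,8a-tetrahydronaphthalen-2(1H)-one | C[C@@H]1CC[C@@H]2C(=C1Cc3c(OCOC)cc(COCOC)cc3OCOC)C=CC(=O)C2(C)C | intermediate
17 | lithium (5S,6R,8aR)-5-(ArCH2)-1,1,5,6-tetramethyl-1,5,6,7,8,8a-hexahydronaphthalen-2-olate | C[C@@H]1CC[C@@H]2C(=CC=C(O[Li])C2(C)C)[C@@]1(C)Cc3c(OCOC)cc(COCOC)cc3OCOC | intermediate
18 | (5S,6R,8aR)-5-(ArCH2)-1,1,5,6-tetramethyl-3,5,6,7,8,8a-hexahydronaphthalen-2(1H)-one | C[C@@H]1CC[C@@H]2C(=CCC(=O)C2(C)C)[C@@]1(C)Cc3c(OCOC)cc(COCOC)cc3OCOC | intermediate
19 | (2R,5S,6R,8aR)-5-(ArCH2)-1,1,5,6-tetramethyl-1,2,3,5,6,7,8,8a-octahydronaphthalen-2-ol | C[C@@H]1CC[C@@H]2C(=CC[C@@H](O)C2(C)C)[C@@]1(C)Cc3c(OCOC)cc(COCOC)cc3OCOC | intermediate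
20 | 2-{[(1S,2R,4aR,6R)-6-hydroxy-1,2,5,5-tetramethyl-1,2,3,4,4a,5,6,7-octahydronaphthalen-1-yl]methyl}-5-(hydroxymethyl)benzene-1,3-diol | C[C@@H]1CC[C@@H]2C(=CC[C@@H](O)C2(C)C)[C@@]1(C)Cc3c(O)cc(CO)cc3O | intermediate
21 | 2,4-dihydroxy-6-(hydroxymethyl)-3-{[(1S,2R,4aR,6R)-6-hydroxy-1,2,5,5-tetramethyl-1,2,3,4,4a,5,6,7-octahydronaphthalen-1-yl]methyl}benzaldehyde | C[C@@H]1CC[C@@H]2C(=CC[C@@H](O)C2(C)C)[C@@]1(C)Cc1c(O)cc(CO)c(C=O)c1O | target

**Count and risks**

Total step count: 12. Longest linear sequence: 11 steps (1, 2, then 4 to 12).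

Steps most likely to fail:

1. Step 9. The methyl group may be transferred to C1 (1,4-addition) or to the carbonyl instead of the fully substituted δ-carbon C9, or the cuprate may simply react too slowly at this hindered terminus. Fallback: set out from keto-enal 15 and add Me2CuLi/Me3SiCl in the 1,4 sense to the β,β-disubstituted enal, an established way to make quaternary carbons. The methyl should enter anti to the pseudoaxial H8 of the diequatorial conformer and give, after hydrolysis, the keto-aldehyde F1. Intramolecular aldol condensation of F1 gives the conjugated enone F2, and γ-deprotonation at C10 with KN(SiMe3)2 followed by kinetic protonation with AcOH moves the alkene out of conjugation and returns to 18.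

2. Step 5. Hydride may attack the carbonyl (1,2-reduction) or fail to reach the β-carbon, which carries a 2,6-disubstituted aryl group. Fallback: make the C9–C11 bond by enolate alkylation instead. Reduce 4 with NaBH4 to the benzylic alcohol F3, convert it with CBr4/PPh3 into the benzylic bromide F4, and alkylate the lithium enolate of 7 (LiN(i-Pr)2, −78 °C) with F4 to give the 2-benzyl ketone F5 as C9 epimers. Enolisation toward C9 with KN(SiMe3)2 and trapping with PhNTf2 returns to 13.

3. Step 12. Formylation of the polyhydroxylated substrate may stall at the hindered ring position, go on to a second formylation, or be diverted by acetal formation with the neighbouring CH2OH. Fallback: set out from 19, lithiate with excess n-BuLi/TMEDA at the ring position between OMOM and CH2OMOM (directed ortho-metalation, after deprotonation of the C3 hydroxyl) and quench with DMF to give the protected aldehyde F6. Removal of the three acetals as in step 11 returns to 21.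

**Further compounds**

F1 | step 9 | (2S,3R,6R)-2-(ArCH2)-2,3-dimethyl-6-(2-methyl-3-oxobutan-2-yl)cyclohexane-1-carbaldehyde, C1 epimers | C[C@@H]1CC[C@@H](C(C)(C)C(C)=O)C(C=O)[C@@]1(C)Cc2c(OCOC)cc(COCOC)cc2OCOC
F2 | step 9 | (5S,6R,8aR)-5-(ArCH2)-1,1,5,6-tetramethyl-4a,5,6,7,8,8a-hexahydronaphthalen-2(1H)-one, C4a epimers | C[C@@H]1CC[C@@H]2C(C=CC(=O)C2(C)C)[C@@]1(C)Cc3c(OCOC)cc(COCOC)cc3OCOC
F3 | step 5 | [2,6-bis(methoxymethoxy)-4-[(methoxymethoxy)methyl]phenyl]methanol | OCc1c(OCOC)cc(COCOC)cc1OCOC
F4 | step 5 | 2-(bromomethyl)-1,3-bis(methoxymethoxy)-5-[(methoxymethoxy)methyl]benzene | BrCc1c(OCOC)cc(COCOC)cc1OCOC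
F5 | step 5 | (3R,6S)-2-(ArCH2)-3-methyl-6-(2-methylbut-3-en-2-yl)cyclohexan-1-one, C2 epimers | C[C@@H]1CC[C@@H](C(C)(C)C=C)C(=O)C1Cc2c(OCOC)cc(COCOC)cc2OCOC
F6 | step 12 | 3-{[(1S,2R,4aR,6R)-6-hydroxy-1,2,5,5-tetramethyl-1,2,3,4,4a,5,6,7-octahydronaphthalen-1-yl]methyl}-2,4-bis(methoxymethoxy)-6-[(methoxymethoxy)methyl]benzaldehyde | C[C@@H]1CC[C@@H]2C(=CC[C@@H](O)C2(C)C)[C@@]1(C)Cc3c(OCOC)cc(COCOC)c(C=O)c3OCOC
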